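Amounts first: each flask gets starting material in portions and 0.700 equiv of coupling partner, and I want the product that stands in each at the end.

| flask | starting material | coupling partner | initiator | remark | time |
|---|---|---|---|---|---|
| Saturday's | 0.021 M (in portions, 4) | 0.70 equiv | 0.5 mol% | run made earlier; portions every 8.0 s |  |
| Friday's | 0.062 M (in portions, 4) | 0.70 equiv | 0.5 mol% | run made earlier; portions every 8.0 s |  |
| Wednesday's | 0.24 M (in portions, 4) | 0.70 equiv | 0.5 mol% | run made earlier; portions every 8.0 s |  |
| oak | 0.020 M (in portions, 4) | 0.700 equiv | 0.5 mol% | the portions of starting material follow each other after 8.0 s, the first at the start | 3.0 min |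
| larch | 0.060 M (in portions, 4) | 0.700 equiv | 0.5 mol% | the portions of starting material follow each other after 8.0 s, the first at the start | 3.0 min |
| ash | 0.20 M (in portions, 4) | 0.700 equiv | 0.5 mol% | the portions of starting material follow each other after 8.0 s, the first at the start | 3.0 min |

- Saturday's (time / s: product / %, starting material / %): 12.0: 5.3, 43.9; 30.0: 21.7, 77.7; 60.0: 42.8, 50.1; 90.0: 57.8, 35.7; 120: 65.1, 26.0
- Friday's (time / s: product / %, starting material / %): 25.0: 24.9, 72.9; 50.0: 53.5, 39.8; 80.0: 69.3, 23.3; 90.0: 69.8, 23.2; 120: 69.1, 20.9
- Wednesday's (time / s: product / %, starting material / %): 10.0: 12.9, 39.2; 20.0: 29.6, 43.9; 40.0: 66.7, 31.1; 60.0: 71.7, 25.7; 120: 71.4, 21.9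

(standard deviation of a reading: 1 percentage point)

- "hardly changes" means that all values lie within two and a half points (for a concentration: within two and a half percent of the largest)

- [product] at the end for oak, larch, ash, in this order
- the course of these numbers from the first flask to the last (rises, then falls / falls all the way / falls, then rises / rises all the way / hardly changes)

Friday's run levels at 69.8% and Wednesday's at 71.4% of the starting material charged, against 0.70 equiv of coupling partner, and Wednesday's still shows 21.9% of starting material. So I read one product per coupling partner, with the partner as limiting reagent. I call the partner's charge in molarity the ceiling 0.0140 M for oak, which makes 0.0420 M for larch and 0.140 M for ash.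

Friday's run is flat by 80.0 s and Wednesday's by 60.0 s, well inside 3.0 min. Larch sits beside Friday's charge and ash lies between the two, so I put both at their ceilings.

Oak is the doubtful flask: Saturday's run, nearly its twin, still climbs at 120 s. I treat the gap to the ceiling as a first-order tail. The gap is 27.2% at 60.0 s and 4.90% at 120 s, a time constant of 35.0 s. The 60.0 s still left are longer, so I expect the gap to shrink to 0.883%.

The weak link is that time constant, since a slowing tail could hide in a two-point reading. So I go round again on the last window alone, from a gap of 12.2% at 90.0 s. It reads 32.9 s, which is shorter but rests on readings with a scatter of 1 percentage point, and it points to a final gap of 0.790%. I commit to 0.0138 M for oak, with larch and ash at their ceilings.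

The forecast gives 0.0138 M, 0.042 M, 0.14 M, rises all the way. In its words, “The percentage yield hardly changes, but the concentration rises all the way”.

The flasks give 0.0140 M, 0.0420 M, 0.140 M: rises all the way.

    2 chain carrier → ended chains B (k = 5.60 × 10⁷ /M/s)
    initiator → 2 initiating radical (k = 0.00950 /s)
    starting material + initiating radical ⇌ chain carrier (K = 2.70 × 10⁵ /M, k = 32000 /M/s)
    coupling partner + chain carrier → product + initiating radical (k = 2.00 × 10⁶ /M/s)
    starting material ⇌ dormant form (K = 2.00, k = 0.00210 /s)
    2 initiating radical → ended chains A (k = 4.60 × 10⁶ /M/s)

Oak ends at 0.0140 M against its ceiling of 0.0140 M, and ash at 0.140 M against 0.140 M. In ash the falling level of coupling partner is the largest single effect on the end product: with that level held, ash gives 0.190 M instead of 0.140 M, while the turning of starting material into dormant form, 9.15% at 3.00 min, makes no difference to that product. In oak the falling level is not the reason for the end product: holding it moves that product from 0.0140 M to 0.0144 M.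

The runs are calculated for substances that don't exist, noise included.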